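Reading "zero order" into a rate that barely answers to X is the trap here: that word describes one end of a curve, not a flask.

| setting | Saturday's | Friday's | Monday's |
|---|---|---|---|
| Q | 0.150 M | 0.150 M | 0.150 M |
| X | 0.225 M | 0.450 M | 0.780 M |
| L | 0.00300 M | 0.00300 M | 0.00300 M |
| time |  |  | 40 min |

- Saturday's run (time / min: [Q] / M): 1.6: 0.1423; 3.0: 0.1387; 5.8: 0.1262; 11: 0.1091; 21: 0.0757; 40: 0.0347
- Friday's run (time / min: [Q] / M): 1.6: 0.1428; 3.0: 0.1342; 5.8: 0.1229; 11: 0.1038; 21: 0.0691; 40: 0.0297

(scatter of a reading: 8 × 10⁻⁴ M)

1. apparent order in [X] of the starting rate, round the charge of the Saturday's run (the rate where two percent of its Q have turned into J)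
2. Q in the Monday's run at 40 min, as a share of the Q charged

- Overall: Q + X -> J, with L as catalyst.
- Constant volume, constant temperature.
- The analysis sees a species whether free or bound.
- "The second partner" is X.
- An order is taken over about fifteen percent of the charge, up and down.

Two chemists dispute Monday's flask. Over the first 11 min, Saturday's mean rate of loss of Q is 0.00372 M min⁻¹ and Friday's, with twice the X, is 0.00420 M min⁻¹, a ratio of 1.13. The first chemist calls X saturated on that 1.13, so for him Monday repeats Friday and leaves 19.8% of its Q at 40 min.

The second solves both ends and joins them. She takes it that with little X the rate follows X and with much X it ignores X, so the minutes per molar of J are a part R, set by Q, plus c/X, with c a constant. In this joined law, the ping-pong form, the share of c/X in those minutes is the local order in X. Saturday against Friday, at their charges of X, reads 13.9 min for c, which she names the X toll, so Saturday's share over those first minutes is 0.229, a reading that carries the scatter.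

For Monday she compares with Friday. Summed while X falls, the toll costs c times the logarithm of X at the start over X at the end, so across the 0.120 M of Q that Friday loses, Monday's lighter toll saves 1.99 min. Friday's last stretch reads a loss of Q at 0.0444 min⁻¹, and spending the saved minutes at that pace gives about 18.1% for Monday.

That is my reckoning too. The forecast takes the same side with other numbers, an order of 0.2 and a Monday share of 18.7%; the gap between the runs, it says, “suggests a ping-pong type of law”. Its toll is 11 min against my 13.9 min, and my order is higher than its own.

    L + Q → Oz + Z (20.70 L mol⁻¹ min⁻¹)
    Oz + X → J + L (97.80 L mol⁻¹ min⁻¹)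
    L + Q ⇌ LQ, settled at all times (3.900 L mol⁻¹)
    2 X ⇌ X2, settled at all times (33.40 L mol⁻¹)

Monday's flask gives 17.9%, below Friday's 19.8%, so the first chemist loses; the order in X round Saturday's charge is 0.16. Early on, with equal J made, Friday's rate is 1.1 times Saturday's. The first view has its region in the tail of Friday's run: with about 0.330 M of X unreacted at 40 min, and the mean rate from 21 min on, the toll reads 8.73% of the minutes per molar. Until J reaches half the Q charged, the toll, with X falling, puts Saturday behind Friday by 3.10 min, and the two runs reach that point at 21.7 min and 19.7 min, which is 2.00 min apart.

The data are simulated with constants of no real substance; the scatter is artificial.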